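**Retrosynthetic overview**
1. The target comes from its tetra-silyl ether by one buffered fluoride step; nothing else follows the key step.
2. Key disconnection C2–C1′: C2 is the β-carbon of the C4 ketone (through C3) in the pyranone ring and also carries O1. The bond therefore maps onto an enantioselective Rh(I) 1,4-addition of a catechol-derived arylboronic acid to the flat C2=C3 vinylogous ester of a fully substituted 4H-chromen-4-one. Two achiral halves are joined and the only stereocentre (2S) is created in the same event.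
3. Chromone half: benzylic CH2–C(sp2) Negishi coupling of an 8-(bromomethyl)chromone with a (Z)-alkenylzinc. The Z geometry comes from chelate-controlled carbomagnesiation of propargyl alcohol and is carried through with retention.
4. Aryl half: 4-bromocatechol, silylation, then lithiation–borylation.
5. Ring order: both benzene rings are bought; the pyranone ring is closed first (enaminone cyclisation of a 2-hydroxyacetophenone); no ring is formed later.

Key step: step 9

Remark (assumption on the chemistry): the target is read as the (2S)-flavanone with a (Z) side chain (CH2OH cis to the benzylic CH2); the sense of induction in step 9 is assumed to follow that of cyclic enones with (S)-biaryl bisphosphines, and the (R)-ligand would be used if it proved opposite.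

**Route**

Step 1
Reactants: 1 prop-2-yn-1-ol
Product: 3 (Z)-3-iodo-2-methylprop-2-en-1-ol, via alkenylmagnesium alkoxide 2 (not isolated)
Conditions: MeMgBr (2.5 equiv), CuI (10 mol %), THF/Et2O, −10 °C → rt; then I2, −20 → 0 °C; H2O (aq. Na2S2O3)
Reagents that add atoms: methylmagnesium bromide C[Mg]Br; iodine II
Why: Copper-catalysed anti-carbomagnesiation of the propargylic magnesium alkoxide puts CH3 on C2 and Mg on C3, the five-membered alkoxide chelate holds Mg cis to CH2O, and iodinolysis with retention should give the Z iodide (I cis to CH2OH).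

Step 2
Reactants: 3 (Z)-3-iodo-2-methylprop-2-en-1-ol
Product: 4 tert-butyl{[(Z)-3-iodo-2-methylprop-2-en-1-yl]oxy}dimethylsilane
Conditions: TBSCl, imidazole, CH2Cl2, 0 °C → rt
Reagents that add atoms: tert-butyldimethylsilyl chloride CC(C)(C)[Si](C)(C)Cl
Why: Standard silylation of a primary alcohol, which removes the acidic proton before the halogen–lithium exchange of step 6.

Step 3
Reactants: 5 1-(2,4-dihydroxy-3-methylphenyl)ethan-1-one
Product: 6 1-{2-hydroxy-3-methyl-4-[tri(propan-2-yl)silyloxy]phenyl}ethan-1-one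
Conditions: TIPSCl (1.05 equiv), imidazole, DMF, 0 °C → rt
Reagents that add atoms: triisopropylsilyl chloride CC(C)[Si](Cl)(C(C)C)C(C)C
Why: Selective phenol silylation should take the 4-OH only, because the 2-OH is held in the hydrogen bond to the acetyl group.

Step 4
Reactants: 6 1-{2-hydroxy-3-methyl-4-[tri(propan-2-yl)silyloxy]phenyl}ethan-1-one
Product: 8 8-methyl-7-[tri(propan-2-yl)silyloxy]-4H-chromen-4-one, via enaminone 7 (not isolated)
Conditions: DMF-DMA, PhMe, 90 °C; then aq. HCl, CH2Cl2, rt
Reagents that add atoms: N,N-dimethylformamide dimethyl acetal COC(OC)N(C)C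
Why: Condensation of the acetyl CH3 with the amide acetal gives the enaminone, and acid then drives 6-endo addition of the 2-OH to its β-carbon with loss of dimethylamine (enaminone route to chromones), which closes the pyranone ring.

Step 5
Reactants: 8 8-methyl-7-[tri(propan-2-yl)silyloxy]-4H-chromen-4-one
Product: 9 8-(bromomethyl)-7-[tri(propan-2-yl)silyloxy]-4H-chromen-4-one
Conditions: NBS (1.05 equiv), AIBN (5 mol %), PhCF3, 85 °C
Reagents that add atoms: N-bromosuccinimide O=C1CCC(=O)N1Br
Why: Wohl–Ziegler bromination at the 8-methyl group, the only benzylic C–H; the bulky TIPS ether next to C6 and the electron-poor vinylogous-ester ring should hold back nuclear bromination at C6 and C3.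

Step 6
Reactants: 4 tert-butyl{[(Z)-3-iodo-2-methylprop-2-en-1-yl]oxy}dimethylsilane, 9 8-(bromomethyl)-7-[tri(propan-2-yl)silyloxy]-4H-chromen-4-one
Product: 12 8-[(Z)-4-(tert-butyldimethylsilyloxy)-3-methylbut-2-en-1-yl]-7-[tri(propan-2-yl)silyloxy]-4H-chromen-4-one, via alkenyllithium 10 (not isolated), via alkenylzinc bromide 11 (not isolated)
Conditions: 4, t-BuLi (2 equiv), Et2O, −78 °C; ZnBr2, THF, −78 → 0 °C; then 9, Pd(PPh3)4 (5 mol %), THF, rt
Reagents that add atoms: none
Why: Negishi coupling: I/Li exchange and transmetalation to zinc proceed with retention at the alkenyl carbon and Pd(0) inserts quickly into the benzylic C–Br bond, so the Z geometry should pass into 12 while the alkenylzinc leaves the chromone carbonyl alone.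

Step 7
Reactants: 13 4-bromobenzene-1,2-diol
Product: 14 4-bromo-1,2-bis(tert-butyldimethylsilyloxy)benzene
Conditions: TBSCl (2.3 equiv), imidazole, DMF, rt
Reagents that add atoms: tert-butyldimethylsilyl chloride CC(C)(C)[Si](C)(C)Cl
Why: Standard double silylation of the catechol, which masks the chelating diol for the metal-mediated steps.

Step 8
Reactants: 14 4-bromo-1,2-bis(tert-butyldimethylsilyloxy)benzene
Product: 17 [3,4-bis(tert-butyldimethylsilyloxy)phenyl]boronic acid, via aryllithium 15 (not isolated), via lithium aryltriisopropoxyborate 16 (not isolated)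
Conditions: n-BuLi, THF, −78 °C; B(OiPr)3, −78 °C → rt; then 1 M HCl to pH 5
Reagents that add atoms: triisopropyl borate CC(C)OB(OC(C)C)OC(C)C; water O
Why: Lithiation–borylation: Br/Li exchange at −78 °C, trapping with the borate and mild hydrolysis; the lithium sits meta and para to the silyloxy groups, so no silyl shift to carbon is expected.

Step 9
Reactants: 12 8-[(Z)-4-(tert-butyldimethylsilyloxy)-3-methylbut-2-en-1-yl]-7-[tri(propan-2-yl)silyloxy]-4H-chromen-4-one, 17 [3,4-bis(tert-butyldimethylsilyloxy)phenyl]boronic acid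
Product: 18 (2S)-2-[3,4-bis(tert-butyldimethylsilyloxy)phenyl]-8-[(Z)-4-(tert-butyldimethylsilyloxy)-3-methylbut-2-en-1-yl]-7-[tri(propan-2-yl)silyloxy]-2,3-dihydro-4H-chromen-4-one
Conditions: 17 (2.5 equiv), [RhCl(C2H4)2]2 (2.5 mol %), (S)-MeO-F12-BIPHEP (5.5 mol %), aq. KOH (10 mol %), CH2Cl2/H2O, rt
Reagents that add atoms: none
Why: Transmetalation of 17 to the hydroxo-Rh(I)–bisphosphine gives an aryl-Rh(I) that binds the C2=C3 bond of 12 and inserts it with aryl delivery to C2; water protonates the resulting oxa-π-allyl Rh enolate at C3 and returns Rh–OH. The closest known reaction type is the Rh-catalysed asymmetric conjugate arylation of 4H-chromen-4-ones with arylboronic acids to flavanones (Hayashi–Miyaura reaction). No ring is closed: the pyranone ring is already present and only changes from enone to saturated ketone. C2 is the only new stereocentre and is set by the C2-symmetric (S)-bisphosphine, whose quadrant blocking should make the chromone bind so that aryl adds to the Re face of C2 (2S). The step needs 1,4- over 1,2-addition, a single addition, and no β-aryloxide elimination of the Rh enolate (ring opening would scramble C2); the soft aryl-Rh, the near-neutral two-phase medium that protonates the enolate quickly, and a substrate whose C2=C3 bond is the only electron-poor alkene and carries only H at C2 should secure this. The isolated trisubstituted alkene and the four silyl ethers should be inert to Rh(I).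

Step 10
Reactants: 18 (2S)-2-[3,4-bis(tert-butyldimethylsilyloxy)phenyl]-8-[(Z)-4-(tert-butyldimethylsilyloxy)-3-methylbut-2-en-1-yl]-7-[tri(propan-2-yl)silyloxy]-2,3-dihydro-4H-chromen-4-one
Product: 19 (2S)-2-(3,4-dihydroxyphenyl)-7-hydroxy-8-[(Z)-4-hydroxy-3-methylbut-2-en-1-yl]-2,3-dihydro-4H-chromen-4-one
Conditions: TBAF (6 equiv), AcOH (7 equiv), THF, 0 °C → rt
Reagents that add atoms: none
Why: Fluoride-induced desilylation of three aryl and one primary alkyl silyl ether; the acetic acid buffer keeps phenoxide basicity low, so the flavanone should not open by retro-oxa-Michael reaction and C2 should keep its configuration.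

**Compound list**
1 | prop-2-yn-1-ol | C#CCO | starting material
2 | bromomagnesium (Z)-3-(bromomagnesio)-2-methylprop-2-en-1-olate | C/C(=C/[Mg]Br)CO[Mg]Br | intermediate (not isolated)
3 | (Z)-3-iodo-2-methylprop-2-en-1-ol | C/C(=C/I)CO | intermediate
4 | tert-butyl{[(Z)-3-iodo-2-methylprop-2-en-1-yl]oxy}dimethylsilane | C/C(=C/I)CO[Si](C)(C)C(C)(C)C | intermediate
5 | 1-(2,4-dihydroxy-3-methylphenyl)ethan-1-one | CC(=O)c1ccc(O)c(C)c1O | starting material
6 | 1-{2-hydroxy-3-methyl-4-[tri(propan-2-yl)silyloxy]phenyl}ethan-1-one | CC(=O)c1ccc(O[Si](C(C)C)(C(C)C)C(C)C)c(C)c1O | intermediate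
7 | (E)-3-(dimethylamino)-1-{2-hydroxy-3-methyl-4-[tri(propan-2-yl)silyloxy]phenyl}prop-2-en-1-one | CN(C)/C=C/C(=O)c1ccc(O[Si](C(C)C)(C(C)C)C(C)C)c(C)c1O | intermediate (not isolated)
8 | 8-methyl-7-[tri(propan-2-yl)silyloxy]-4H-chromen-4-one | Cc1c(O[Si](C(C)C)(C(C)C)C(C)C)ccc2c(=O)ccoc12 | intermediate
9 | 8-(bromomethyl)-7-[tri(propan-2-yl)silyloxy]-4H-chromen-4-one | BrCc1c(O[Si](C(C)C)(C(C)C)C(C)C)ccc2c(=O)ccoc12 | intermediate
10 | [(Z)-3-(tert-butyldimethylsilyloxy)-2-methylprop-1-en-1-yl]lithium | C/C(=C/[Li])CO[Si](C)(C)C(C)(C)C | intermediate (not isolated)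
11 | [(Z)-3-(tert-butyldimethylsilyloxy)-2-methylprop-1-en-1-yl]zinc bromide | C/C(=C/[Zn]Br)CO[Si](C)(C)C(C)(C)C | intermediate (not isolated)
12 | 8-[(Z)-4-(tert-butyldimethylsilyloxy)-3-methylbut-2-en-1-yl]-7-[tri(propan-2-yl)silyloxy]-4H-chromen-4-one | C/C(=C/Cc1c(O[Si](C(C)C)(C(C)C)C(C)C)ccc2c(=O)ccoc12)CO[Si](C)(C)C(C)(C)C | intermediate
13 | 4-bromobenzene-1,2-diol | Oc1ccc(Br)cc1O | starting material
14 | 4-bromo-1,2-bis(tert-butyldimethylsilyloxy)benzene | CC(C)(C)[Si](C)(C)Oc1ccc(Br)cc1O[Si](C)(C)C(C)(C)C | intermediate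
15 | [3,4-bis(tert-butyldimethylsilyloxy)phenyl]lithium | [Li]c1ccc(O[Si](C)(C)C(C)(C)C)c(O[Si](C)(C)C(C)(C)C)c1 | intermediate (not isolated)
16 | lithium [3,4-bis(tert-butyldimethylsilyloxy)phenyl]tri(propan-2-yloxy)borate | [Li+].CC(C)O[B-](OC(C)C)(OC(C)C)c1ccc(O[Si](C)(C)C(C)(C)C)c(O[Si](C)(C)C(C)(C)C)c1 | intermediate (not isolated)
17 | [3,4-bis(tert-butyldimethylsilyloxy)phenyl]boronic acid | OB(O)c1ccc(O[Si](C)(C)C(C)(C)C)c(O[Si](C)(C)C(C)(C)C)c1 | intermediate
18 | (2S)-2-[3,4-bis(tert-butyldimethylsilyloxy)phenyl]-8-[(Z)-4-(tert-butyldimethylsilyloxy)-3-methylbut-2-en-1-yl]-7-[tri(propan-2-yl)silyloxy]-2,3-dihydro-4H-chromen-4-one | C/C(=C/Cc1c(O[Si](C(C)C)(C(C)C)C(C)C)ccc2c1O[C@H](c1ccc(O[Si](C)(C)C(C)(C)C)c(O[Si](C)(C)C(C)(C)C)c1)CC2=O)CO[Si](C)(C)C(C)(C)C | intermediate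
19 | (2S)-2-(3,4-dihydroxyphenyl)-7-hydroxy-8-[(Z)-4-hydroxy-3-methylbut-2-en-1-yl]-2,3-dihydro-4H-chromen-4-one | C/C(=C/Cc1c(O)ccc2c1O[C@H](c1ccc(O)c(O)c1)CC2=O)CO | target

**Step count and risks**
Total steps: 10. Longest linear sequence: 6 (steps 3, 4, 5, 6, 9, 10).

Steps most likely to fail:

1. Step 9. The 7-silyloxy donor lowers the electrophilicity of C2, so insertion may be slower than protodeboronation of the electron-rich boronic acid. β-Aryloxide elimination of the Rh enolate would open the ring and erode the enantiomeric purity, and the facial discrimination itself may be insufficient. The fallback sets out from 12 (with 17) and returns at 18. The addition is run without chiral control using the more active diene complex [Rh(OH)(cod)]2 in dioxane/H2O, which should give the racemic tetra-silyl flavanone F1. F1 is then resolved kinetically by asymmetric transfer hydrogenation (Noyori-type Ru(p-cymene)–TsDPEN catalyst, HCO2H/Et3N, EtOAc, rt, stopped near half conversion), using the catalyst antipode that reduces the (2R)-ketone faster to the cis-(2R,4R)-flavan-4-ol F2. The unreduced (2S)-ketone is 18 and is separated from F2 by chromatography.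

2. Step 5. Ionic bromination of the ring (C6, C3) may compete with hydrogen abstraction from the methyl group, and the benzylic position may be brominated twice. The fallback sets out from 4 and returns at 12; it makes the aryl–CH2 bond instead and bypasses steps 5 and 6.
   - Compound 4 is lithiated as in step 6 (via 10) and treated with 2-(chloromethyl)-4,4,5,5-tetramethyl-1,3,2-dioxaborolane; Matteson homologation with 1,2-shift of the alkenyl group should give the (Z)-allylboronate tert-butyl{[(Z)-2-methyl-4-(4,4,5,5-tetramethyl-1,3,2-dioxaborolan-2-yl)but-2-en-1-yl]oxy}dimethylsilane F3.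
   - Purchased 7-hydroxy-4H-chromen-4-one F4 is iodinated at C8, the position activated by both O1 and the 7-OH (NIS, DMF), to give 7-hydroxy-8-iodo-4H-chromen-4-one F5.
   - F5 is silylated (TIPSCl, imidazole) to 8-iodo-7-[tri(propan-2-yl)silyloxy]-4H-chromen-4-one F6.
   - An α-selective Suzuki–Miyaura allyl–aryl coupling of F3 with F6 (Pd–NHC precatalyst Pd-PEPPSI-IPent, aq. KOH, THF) should give 12. Retention of the Z geometry through the π-allyl stage is the point that would need to be checked.

3. Step 10. The primary alkyl silyl ether is cleaved much more slowly than the three aryl silyl ethers, and the long fluoride exposure this forces may open the flavanone (retro-oxa-Michael, assisted by the freed 4′-phenol) and scramble C2. The fallback sets out from 12 and returns at 19; it takes the slow cleavage out of the last step.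
   - The alkyl TBS group of 12 is removed first by acidic methanolysis (PPTS, MeOH, rt), which should leave the aryl TIPS ether and give 8-[(Z)-4-hydroxy-3-methylbut-2-en-1-yl]-7-[tri(propan-2-yl)silyloxy]-4H-chromen-4-one F7.
   - The conditions of step 9 are applied to F7 and 17 (free alcohols are tolerated by Rh(I)) to give (2S)-2-[3,4-bis(tert-butyldimethylsilyloxy)phenyl]-8-[(Z)-4-hydroxy-3-methylbut-2-en-1-yl]-7-[tri(propan-2-yl)silyloxy]-2,3-dihydro-4H-chromen-4-one F8.
   - F8 carries only fast-cleaving phenolic silyl ethers, so a short treatment with TBAF/AcOH at 0 °C should give 19.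

**Further compounds**
F1 | step 9 | rac-2-[3,4-bis(tert-butyldimethylsilyloxy)phenyl]-8-[(Z)-4-(tert-butyldimethylsilyloxy)-3-methylbut-2-en-1-yl]-7-[tri(propan-2-yl)silyloxy]-2,3-dihydro-4H-chromen-4-one | C/C(=C/Cc1c(O[Si](C(C)C)(C(C)C)C(C)C)ccc2c1OC(c1ccc(O[Si](C)(C)C(C)(C)C)c(O[Si](C)(C)C(C)(C)C)c1)CC2=O)CO[Si](C)(C)C(C)(C)C
F2 | step 9 | (2R,4R)-2-[3,4-bis(tert-butyldimethylsilyloxy)phenyl]-8-[(Z)-4-(tert-butyldimethylsilyloxy)-3-methylbut-2-en-1-yl]-7-[tri(propan-2-yl)silyloxy]-3,4-dihydro-2H-chromen-4-ol | C/C(=C/Cc1c(O[Si](C(C)C)(C(C)C)C(C)C)ccc2c1O[C@@H](c1ccc(O[Si](C)(C)C(C)(C)C)c(O[Si](C)(C)C(C)(C)C)c1)C[C@H]2O)CO[Si](C)(C)C(C)(C)C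
F3 | step 5 | tert-butyl{[(Z)-2-methyl-4-(4,4,5,5-tetramethyl-1,3,2-dioxaborolan-2-yl)but-2-en-1-yl]oxy}dimethylsilane | C/C(=C/CB1OC(C)(C)C(C)(C)O1)CO[Si](C)(C)C(C)(C)C
F4 | step 5 | 7-hydroxy-4H-chromen-4-one (purchased) | O=c1ccoc2cc(O)ccc12
F5 | step 5 | 7-hydroxy-8-iodo-4H-chromen-4-one | O=c1ccoc2c(I)c(O)ccc12
F6 | step 5 | 8-iodo-7-[tri(propan-2-yl)silyloxy]-4H-chromen-4-one | O=c1ccoc2c(I)c(O[Si](C(C)C)(C(C)C)C(C)C)ccc12
F7 | step 10 | 8-[(Z)-4-hydroxy-3-methylbut-2-en-1-yl]-7-[tri(propan-2-yl)silyloxy]-4H-chromen-4-one | C/C(=C/Cc1c(O[Si](C(C)C)(C(C)C)C(C)C)ccc2c(=O)ccoc12)CO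
F8 | step 10 | (2S)-2-[3,4-bis(tert-butyldimethylsilyloxy)phenyl]-8-[(Z)-4-hydroxy-3-methylbut-2-en-1-yl]-7-[tri(propan-2-yl)silyloxy]-2,3-dihydro-4H-chromen-4-one | C/C(=C/Cc1c(O[Si](C(C)C)(C(C)C)C(C)C)ccc2c1O[C@H](c1ccc(O[Si](C)(C)C(C)(C)C)c(O[Si](C)(C)C(C)(C)C)c1)CC2=O)CO
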